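**Plan**
- Retrosynthesis cuts, in order: the acetate C–O bond; the ring-B C6′–CO2H bond (back to a C–H flanked by two oxygens); the ring-A C2–CH2O bond; the ring-A C1–C6 bond; the ether O–C1 bond at the sp3 stage; the ring-B C4′–prenyl bond.
- Enabling feature: ring A (C1 O-aryl, C2 CH2OAc, C4 CH3, C6 OH) has a near mirror plane through C1 and C4, so C2 and C6 can both descend from the two equivalent carbonyl carbons of a Cs-symmetric 2-aryloxy-5-methylcyclohexane-1,3-dione.
- Forward: a bromomethyl ketone (from 3-methylglutaric anhydride) O-alkylates the ring-B phenol (ring B is bought as an arene); base then closes ring A as the dione.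
- Ring A is aromatised by O-methylation, alkoxymethyllithium addition with enone transposition, and dehydrogenation; ring B is then carboxylated, the acetals are removed and the primary alcohol is acetylated.
- Stereochemistry: the target has no stereocentre; the one stereocentre of the chain is carried racemic and is erased when ring A becomes aromatic.

Key step: step 8

Remark: ring A is numbered C1 (O-aryl), C2 (CH2OAc), C4 (CH3), C6 (OH) and ring B C1′ (ether), C4′ (prenyl), C5′ (OH), C6′ (CO2H). 2-Bromo-5-methoxyphenol (6) and tributyl[(methoxymethoxy)methyl]stannane (15) are taken as catalogue compounds. All chiral intermediates are racemic.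

**Route**

Step 1
Reactants: 1 3-methylglutaric anhydride
Product: 2 5-methoxy-3-methyl-5-oxopentanoic acid (racemic)
Conditions: MeOH, reflux
Reagents that add atoms: methanol, CO
Why: Alcoholysis of the cyclic anhydride opens it once, and because its two carbonyls are equivalent a single racemic half ester should result.

Step 2
Reactants: 2 5-methoxy-3-methyl-5-oxopentanoic acid (racemic)
Product: 3 methyl 5-chloro-3-methyl-5-oxopentanoate (racemic)
Conditions: (COCl)2, cat. DMF, CH2Cl2, 0 °C → rt
Reagents that add atoms: oxalyl chloride, O=C(Cl)C(=O)Cl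
Why: Vilsmeier-type activation by the chloroiminium salt from oxalyl chloride and DMF should convert the acid into the acid chloride without touching the methyl ester.

Step 3
Reactants: 3 methyl 5-chloro-3-methyl-5-oxopentanoate (racemic)
Product: 5 methyl 6-bromo-3-methyl-5-oxohexanoate (racemic), via diazoketone 4 (not isolated)
Conditions: CH2N2 (excess), Et2O, 0 °C; N2 purge; then 48% aq. HBr, 0 °C
Reagents that add atoms: diazomethane, C=[N+]=[N-]; hydrogen bromide, Br
Why: Acylation of diazomethane by the acid chloride (first stage of the Arndt–Eistert sequence, a second equivalent taking up HCl) gives the diazoketone, which HBr protonates at carbon before bromide displaces dinitrogen to give the bromomethyl ketone.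

Step 4
Reactants: 6 2-bromo-5-methoxyphenol
Product: 7 1-bromo-4-methoxy-2-(methoxymethoxy)benzene
Conditions: MOMCl, i-Pr2NEt, CH2Cl2, 0 °C → rt
Reagents that add atoms: chloromethyl methyl ether, COCCl
Why: Williamson-type O-alkylation with the reactive α-chloro ether installs the MOM acetal, which is stable to every basic step and later directs the lithiation of ring B.

Step 5
Reactants: 7 1-bromo-4-methoxy-2-(methoxymethoxy)benzene; 8 1-bromo-3-methylbut-2-ene (prenyl bromide)
Product: 10 4-methoxy-2-(methoxymethoxy)-1-(3-methylbut-2-enyl)benzene, via aryllithium 9 (not isolated)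
Conditions: n-BuLi, THF, −78 °C; then CuI (0.1 equiv), 8, −78 °C → rt
Reagents that add atoms: none
Why: Bromine–lithium exchange fixes the metal at the former C–Br carbon (ortho to the MOM ether, para to the methoxy group), and copper-assisted SN2 allylation with prenyl bromide should form the aryl–CH2 bond at the unsubstituted allyl terminus.

Step 6
Reactants: 10 4-methoxy-2-(methoxymethoxy)-1-(3-methylbut-2-enyl)benzene
Product: 11 3-(methoxymethoxy)-4-(3-methylbut-2-enyl)phenol
Conditions: NaSEt, DMF, 120 °C; then aq. NH4Cl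
Reagents that add atoms: none
Why: SN2 demethylation of the aryl methyl ether by ethanethiolate in a dipolar aprotic solvent should free the phenol para to the prenyl group, the acetal and the alkene being inert to thiolate.

Step 7
Reactants: 11 3-(methoxymethoxy)-4-(3-methylbut-2-enyl)phenol; 5 methyl 6-bromo-3-methyl-5-oxohexanoate (racemic)
Product: 12 methyl 6-[3-(methoxymethoxy)-4-(3-methylbut-2-enyl)phenoxy]-3-methyl-5-oxohexanoate (racemic)
Conditions: K2CO3, acetone, rt
Reagents that add atoms: none
Why: Williamson ether synthesis in which the phenoxide displaces bromide from the SN2-reactive α-bromo ketone, so the future diaryl ether oxygen is attached at an sp3 carbon and no hindered aryl–oxygen coupling is needed.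

Step 8
Reactants: 12 methyl 6-[3-(methoxymethoxy)-4-(3-methylbut-2-enyl)phenoxy]-3-methyl-5-oxohexanoate (racemic)
Product: 13 2-[3-(methoxymethoxy)-4-(3-methylbut-2-enyl)phenoxy]-5-methylcyclohexane-1,3-dione
Conditions: KOt-Bu (2.2 equiv), THF, 0 °C → rt; then 1 M HCl, 0 °C, to pH 3
Reagents that add atoms: none
Why: KOt-Bu equilibrates the two ketone enolates; the one at the aryloxy-bearing carbon (chain C6, future ring-A C1) adds to the ester carbonyl, methoxide leaves, and the acidic 2-aryloxy-1,3-dione is deprotonated at once, which drains the equilibrium until the cold acidic work-up. The closest known reaction type is the Dieckmann-type intramolecular Claisen condensation of 5-oxo esters to cyclohexane-1,3-diones. Ring A closes as a six-membered ring by 6-exo-trig acyl substitution, forming the ring-A C1–C6 bond (C2 and C6 being equivalent at this stage). No stereocentre is created, and the chain stereocentre becomes C5 of an achiral dione, so racemic 12 should converge on one compound. The step needs regioselectivity between the two enolates, which ring size secures because the other enolate could only give a cyclobutanone and returns by proton exchange. Ring B offers no competing electrophile, since it carries only ether groups and an isolated alkene and no aryl ester, and the hindered base should avoid retro-Claisen opening.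

Step 9
Reactants: 13 2-[3-(methoxymethoxy)-4-(3-methylbut-2-enyl)phenoxy]-5-methylcyclohexane-1,3-dione
Product: 14 3-methoxy-2-[3-(methoxymethoxy)-4-(3-methylbut-2-enyl)phenoxy]-5-methylcyclohex-2-en-1-one (racemic)
Conditions: CH2N2, Et2O–MeOH, 0 °C
Reagents that add atoms: diazomethane, C=[N+]=[N-]
Why: The acidic enol protonates diazomethane and the methyldiazonium ion alkylates the enolate oxygen (O-methylation of a 1,3-dione), and since the two carbonyls are enantiotopic one racemic vinylogous ester should form.

Step 10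
Reactants: 14 3-methoxy-2-[3-(methoxymethoxy)-4-(3-methylbut-2-enyl)phenoxy]-5-methylcyclohex-2-en-1-one (racemic); 15 tributyl[(methoxymethoxy)methyl]stannane
Product: 17 3-[(methoxymethoxy)methyl]-2-[3-(methoxymethoxy)-4-(3-methylbut-2-enyl)phenoxy]-5-methylcyclohex-2-en-1-one (racemic), via tertiary carbinol 16 (not isolated)
Conditions: 15, n-BuLi, THF, −78 °C; then 14, −78 → −40 °C; then 1 M HCl, THF, 0 °C
Reagents that add atoms: none
Why: Stork–Danheiser alkylative carbonyl transposition, in which tin–lithium exchange gives the alkoxymethyllithium (a hydroxymethyl anion equivalent) that adds 1,2 to the vinylogous ester carbonyl, after which dilute acid hydrolyses the enol ether and eliminates water to give the transposed enone carrying the future C2 side chain.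

Step 11
Reactants: 17 3-[(methoxymethoxy)methyl]-2-[3-(methoxymethoxy)-4-(3-methylbut-2-enyl)phenoxy]-5-methylcyclohex-2-en-1-one (racemic)
Product: 19 3-[(methoxymethoxy)methyl]-2-[3-(methoxymethoxy)-4-(3-methylbut-2-enyl)phenoxy]-5-methyl-6-(phenylselanyl)cyclohex-2-en-1-one (expected mainly trans; racemic), via lithium enolate 18 (not isolated)
Conditions: LiN(i-Pr)2, THF, −78 °C; then PhSeBr, −78 °C
Reagents that add atoms: benzeneselenenyl bromide, Br[Se]c1ccccc1
Why: Kinetic deprotonation gives the cross-conjugated α′-enolate at C6, and its selenenylation (enolate α-selenenylation) is much faster than attack on the prenyl alkene and should occur anti to the neighbouring C5 methyl group.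

Step 12
Reactants: 19 3-[(methoxymethoxy)methyl]-2-[3-(methoxymethoxy)-4-(3-methylbut-2-enyl)phenoxy]-5-methyl-6-(phenylselanyl)cyclohex-2-en-1-one
Product: 22 3-[(methoxymethoxy)methyl]-2-[3-(methoxymethoxy)-4-(3-methylbut-2-enyl)phenoxy]-5-methylphenol, via selenoxide 20 (not isolated), via dienone 21 (not isolated)
Conditions: m-CPBA (1.0 equiv), CH2Cl2, −78 °C; then pyridine, −78 °C → rt
Reagents that add atoms: none
Why: Selenide oxidation and selenoxide syn-elimination (selenium is cis to C5–H in the trans isomer) introduce the C5=C6 double bond, and the cyclohexa-2,5-dienone formed is the keto tautomer of the phenol and aromatises by proton shift, while one equivalent of peracid at −78 °C should spare the prenyl alkene.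

Step 13
Reactants: 22 3-[(methoxymethoxy)methyl]-2-[3-(methoxymethoxy)-4-(3-methylbut-2-enyl)phenoxy]-5-methylphenol
Product: 23 1-(methoxymethoxy)-3-[(methoxymethoxy)methyl]-2-[3-(methoxymethoxy)-4-(3-methylbut-2-enyl)phenoxy]-5-methylbenzene
Conditions: MOMCl, i-Pr2NEt, CH2Cl2, 0 °C → rt
Reagents that add atoms: chloromethyl methyl ether, COCCl
Why: O-alkylation of the ring-A phenol (MOM ether formation) removes the acidic proton before the lithiation.

Step 14
Reactants: 23 1-(methoxymethoxy)-3-[(methoxymethoxy)methyl]-2-[3-(methoxymethoxy)-4-(3-methylbut-2-enyl)phenoxy]-5-methylbenzene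
Product: 25 2-(methoxymethoxy)-6-[2-(methoxymethoxy)-6-[(methoxymethoxy)methyl]-4-methylphenoxy]-3-(3-methylbut-2-enyl)benzoic acid, via aryllithium 24 (not isolated)
Conditions: n-BuLi, THF, −20 → 0 °C; then CO2 (g), −78 °C → rt; then 1 M HCl, 0 °C, to pH 3
Reagents that add atoms: carbon dioxide, O=C=O
Why: Directed ortho-metalation: C6′–H of ring B is the only arene C–H flanked by two oxygens (the MOM ether at C5′ and the ether oxygen at C1′), so n-BuLi guided by MOM chelation should deprotonate there and CO2 then carboxylates the aryllithium.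

Step 15
Reactants: 25 2-(methoxymethoxy)-6-[2-(methoxymethoxy)-6-[(methoxymethoxy)methyl]-4-methylphenoxy]-3-(3-methylbut-2-enyl)benzoic acid
Product: 26 2-hydroxy-6-[2-hydroxy-6-(hydroxymethyl)-4-methylphenoxy]-3-(3-methylbut-2-enyl)benzoic acid
Conditions: TMSOTf, 2,2′-bipyridyl, CH2Cl2–MeCN, 0 °C → rt; then H2O
Reagents that add atoms: none
Why: Silyl triflate activation of the acetals buffered by 2,2′-bipyridyl cleaves aryl and alkyl MOM ethers without free acid (acetal cleavage, hydrolysis on adding water), which should avoid cyclisation of the prenyl group onto the neighbouring phenol.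

Step 16
Reactants: 26 2-hydroxy-6-[2-hydroxy-6-(hydroxymethyl)-4-methylphenoxy]-3-(3-methylbut-2-enyl)benzoic acid
Product: 27 6-[2-(acetoxymethyl)-6-hydroxy-4-methylphenoxy]-2-hydroxy-3-(3-methylbut-2-enyl)benzoic acid (7-O-acetylsecopenicillide C)
Conditions: immobilised Candida antarctica lipase B, vinyl acetate, t-BuOMe–THF, 35 °C
Reagents that add atoms: vinyl acetate, C=COC(C)=O
Why: Lipase-catalysed transesterification with the irreversible acyl donor vinyl acetate acylates primary alcohols but not phenols or carboxylic acids, so only the benzylic hydroxyl should be acetylated.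

**Compound list**

1 | 3-methylglutaric anhydride | CC1CC(=O)OC(=O)C1 | starting material
2 | 5-methoxy-3-methyl-5-oxopentanoic acid (racemic) | COC(=O)CC(C)CC(=O)O | intermediate
3 | methyl 5-chloro-3-methyl-5-oxopentanoate (racemic) | COC(=O)CC(C)CC(=O)Cl | intermediate
4 | methyl 6-diazo-3-methyl-5-oxohexanoate (racemic) | COC(=O)CC(C)CC(=O)C=[N+]=[N-] | intermediate (not isolated)
5 | methyl 6-bromo-3-methyl-5-oxohexanoate (racemic) | COC(=O)CC(C)CC(=O)CBr | intermediate
6 | 2-bromo-5-methoxyphenol | COc1ccc(Br)c(O)c1 | starting material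
7 | 1-bromo-4-methoxy-2-(methoxymethoxy)benzene | COCOc1cc(OC)ccc1Br | intermediate
8 | 1-bromo-3-methylbut-2-ene (prenyl bromide) | CC(C)=CCBr | starting material
9 | [4-methoxy-2-(methoxymethoxy)phenyl]lithium | [Li]c1ccc(OC)cc1OCOC | intermediate (not isolated)
10 | 4-methoxy-2-(methoxymethoxy)-1-(3-methylbut-2-enyl)benzene | COCOc1cc(OC)ccc1CC=C(C)C | intermediate
11 | 3-(methoxymethoxy)-4-(3-methylbut-2-enyl)phenol | COCOc1cc(O)ccc1CC=C(C)C | intermediate
12 | methyl 6-[3-(methoxymethoxy)-4-(3-methylbut-2-enyl)phenoxy]-3-methyl-5-oxohexanoate (racemic) | COC(=O)CC(C)CC(=O)COc1ccc(CC=C(C)C)c(OCOC)c1 | intermediate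
13 | 2-[3-(methoxymethoxy)-4-(3-methylbut-2-enyl)phenoxy]-5-methylcyclohexane-1,3-dione | CC1CC(=O)C(Oc2ccc(CC=C(C)C)c(OCOC)c2)C(=O)C1 | intermediate
14 | 3-methoxy-2-[3-(methoxymethoxy)-4-(3-methylbut-2-enyl)phenoxy]-5-methylcyclohex-2-en-1-one (racemic) | COC1=C(Oc2ccc(CC=C(C)C)c(OCOC)c2)C(=O)CC(C)C1 | intermediate
15 | tributyl[(methoxymethoxy)methyl]stannane | CCCC[Sn](CCCC)(CCCC)COCOC | starting material
16 | 3-methoxy-1-[(methoxymethoxy)methyl]-2-[3-(methoxymethoxy)-4-(3-methylbut-2-enyl)phenoxy]-5-methylcyclohex-2-en-1-ol (diastereomer mixture, racemic) | COCOCC1(O)CC(C)CC(OC)=C1Oc2ccc(CC=C(C)C)c(OCOC)c2 | intermediate (not isolated)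
17 | 3-[(methoxymethoxy)methyl]-2-[3-(methoxymethoxy)-4-(3-methylbut-2-enyl)phenoxy]-5-methylcyclohex-2-en-1-one (racemic) | COCOCC1=C(Oc2ccc(CC=C(C)C)c(OCOC)c2)C(=O)CC(C)C1 | intermediate
18 | lithium 5-[(methoxymethoxy)methyl]-6-[3-(methoxymethoxy)-4-(3-methylbut-2-enyl)phenoxy]-3-methylcyclohexa-1,5-dien-1-olate (racemic) | COCOCC1=C(Oc2ccc(CC=C(C)C)c(OCOC)c2)C(O[Li])=CC(C)C1 | intermediate (not isolated)
19 | 3-[(methoxymethoxy)methyl]-2-[3-(methoxymethoxy)-4-(3-methylbut-2-enyl)phenoxy]-5-methyl-6-(phenylselanyl)cyclohex-2-en-1-one (expected mainly trans, racemic) | COCOCC1=C(Oc2ccc(CC=C(C)C)c(OCOC)c2)C(=O)C([Se]c2ccccc2)C(C)C1 | intermediate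
20 | 3-[(methoxymethoxy)methyl]-2-[3-(methoxymethoxy)-4-(3-methylbut-2-enyl)phenoxy]-5-methyl-6-(phenylseleninyl)cyclohex-2-en-1-one | COCOCC1=C(Oc2ccc(CC=C(C)C)c(OCOC)c2)C(=O)C([Se](=O)c2ccccc2)C(C)C1 | intermediate (not isolated)
21 | 3-[(methoxymethoxy)methyl]-2-[3-(methoxymethoxy)-4-(3-methylbut-2-enyl)phenoxy]-5-methylcyclohexa-2,5-dien-1-one | COCOCC1=C(Oc2ccc(CC=C(C)C)c(OCOC)c2)C(=O)C=C(C)C1 | intermediate (not isolated)
22 | 3-[(methoxymethoxy)methyl]-2-[3-(methoxymethoxy)-4-(3-methylbut-2-enyl)phenoxy]-5-methylphenol | COCOCc1cc(C)cc(O)c1Oc1ccc(CC=C(C)C)c(OCOC)c1 | intermediate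
23 | 1-(methoxymethoxy)-3-[(methoxymethoxy)methyl]-2-[3-(methoxymethoxy)-4-(3-methylbut-2-enyl)phenoxy]-5-methylbenzene | COCOCc1cc(C)cc(OCOC)c1Oc1ccc(CC=C(C)C)c(OCOC)c1 | intermediate
24 | [2-(methoxymethoxy)-6-[2-(methoxymethoxy)-6-[(methoxymethoxy)methyl]-4-methylphenoxy]-3-(3-methylbut-2-enyl)phenyl]lithium | COCOCc1cc(C)cc(OCOC)c1Oc1ccc(CC=C(C)C)c(OCOC)c1[Li] | intermediate (not isolated)
25 | 2-(methoxymethoxy)-6-[2-(methoxymethoxy)-6-[(methoxymethoxy)methyl]-4-methylphenoxy]-3-(3-methylbut-2-enyl)benzoic acid | COCOCc1cc(C)cc(OCOC)c1Oc1ccc(CC=C(C)C)c(OCOC)c1C(=O)O | intermediate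
26 | 2-hydroxy-6-[2-hydroxy-6-(hydroxymethyl)-4-methylphenoxy]-3-(3-methylbut-2-enyl)benzoic acid | OCc1cc(C)cc(O)c1Oc1ccc(CC=C(C)C)c(O)c1C(=O)O | intermediate
27 | 6-[2-(acetoxymethyl)-6-hydroxy-4-methylphenoxy]-2-hydroxy-3-(3-methylbut-2-enyl)benzoic acid (7-O-acetylsecopenicillide C) | CC(=O)OCc1cc(C)cc(O)c1Oc1ccc(CC=C(C)C)c(O)c1C(=O)O | target

**Step count**

Total: 16 steps. Longest linear sequence: 13 steps (from 1 through steps 1–3 and 7–16; the branch from 6 through steps 4–6 and 7–16 is equally long).

**Steps most likely to fail**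

Step 14 (lithiation and carboxylation of ring B). Metalation may stray to the benzylic CH2 of the ring-A side chain, to ring-A C5–H beside its MOM ether, or to the allylic-benzylic CH2 of the prenyl group, or may be slow at the crowded C6′ position. The fallback replaces deprotonation by an electrophilic ortho-formylation and sets out from 22.
- Acylation of the ring-A phenol (PivCl, pyridine, CH2Cl2) should give 3-[(methoxymethoxy)methyl]-2-[3-(methoxymethoxy)-4-(3-methylbut-2-enyl)phenoxy]-5-methylphenyl 2,2-dimethylpropanoate F1.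
- Removal of both acetals (TMSOTf, 2,2′-bipyridyl, then H2O) should give 3-(hydroxymethyl)-2-[3-hydroxy-4-(3-methylbut-2-enyl)phenoxy]-5-methylphenyl 2,2-dimethylpropanoate F2, in which only the ring-B phenol is free.
- Magnesium-mediated ortho-formylation (MgCl2, Et3N, paraformaldehyde, MeCN, reflux) can only go to C6′, the single free ortho position of that phenol, and should give 2-[2-formyl-3-hydroxy-4-(3-methylbut-2-enyl)phenoxy]-3-(hydroxymethyl)-5-methylphenyl 2,2-dimethylpropanoate F3.
- Pinnick oxidation (NaClO2, NaH2PO4, 2-methylbut-2-ene, t-BuOH–H2O) should give 2-hydroxy-6-[2-(hydroxymethyl)-4-methyl-6-(2,2-dimethylpropanoyloxy)phenoxy]-3-(3-methylbut-2-enyl)benzoic acid F4.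
- Methanolysis of the pivalate (K2CO3, MeOH) brings the material back to the route at 26.

Step 10 (alkoxymethyllithium addition and transposition). The basic organolithium may enolise the hindered, aryloxy-flanked vinylogous ester at C6 instead of adding to its carbonyl, so that starting material returns, or the reagent may decompose before it adds. The fallback replaces carbonyl addition by cross-coupling and sets out from 13.
- Triflation of either equivalent carbonyl (Tf2O, Et3N, CH2Cl2, −78 °C) should give 2-[3-(methoxymethoxy)-4-(3-methylbut-2-enyl)phenoxy]-5-methyl-3-oxocyclohex-1-en-1-yl trifluoromethanesulfonate F5.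
- Stille coupling with (tributylstannyl)methanol (Pd(PPh3)4, LiCl, dioxane, 90 °C) should give 3-(hydroxymethyl)-2-[3-(methoxymethoxy)-4-(3-methylbut-2-enyl)phenoxy]-5-methylcyclohex-2-en-1-one F6.
- Protection of the alcohol (MOMCl, i-Pr2NEt, CH2Cl2) returns to the route at 17.

Step 16 (enzymatic acetylation). The enzyme may turn over slowly because the benzylic alcohol sits beside the bulky aryloxy group, or acyl transfer to a phenol may compete during long reaction times. The fallback replaces selective acylation by exhaustive acylation followed by selective deacylation and sets out from 26.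
- Ac2O and pyridine, with aqueous work-up to hydrolyse any mixed anhydride, should give 2-acetoxy-6-[2-acetoxy-6-(acetoxymethyl)-4-methylphenoxy]-3-(3-methylbut-2-enyl)benzoic acid F7.
- Pyrrolidine (CH2Cl2, 0 °C) should then aminolyse the two far more electrophilic aryl acetates and leave the primary benzylic acetate, arriving at 27.

**Further compounds**

F1 | step 14 | 3-[(methoxymethoxy)methyl]-2-[3-(methoxymethoxy)-4-(3-methylbut-2-enyl)phenoxy]-5-methylphenyl 2,2-dimethylpropanoate | COCOCc1cc(C)cc(OC(=O)C(C)(C)C)c1Oc1ccc(CC=C(C)C)c(OCOC)c1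
F2 | step 14 | 3-(hydroxymethyl)-2-[3-hydroxy-4-(3-methylbut-2-enyl)phenoxy]-5-methylphenyl 2,2-dimethylpropanoate | OCc1cc(C)cc(OC(=O)C(C)(C)C)c1Oc1ccc(CC=C(C)C)c(O)c1
F3 | step 14 | 2-[2-formyl-3-hydroxy-4-(3-methylbut-2-enyl)phenoxy]-3-(hydroxymethyl)-5-methylphenyl 2,2-dimethylpropanoate | OCc1cc(C)cc(OC(=O)C(C)(C)C)c1Oc1ccc(CC=C(C)C)c(O)c1C=O
F4 | step 14 | 2-hydroxy-6-[2-(hydroxymethyl)-4-methyl-6-(2,2-dimethylpropanoyloxy)phenoxy]-3-(3-methylbut-2-enyl)benzoic acid | OCc1cc(C)cc(OC(=O)C(C)(C)C)c1Oc1ccc(CC=C(C)C)c(O)c1C(=O)O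
F5 | step 10 | 2-[3-(methoxymethoxy)-4-(3-methylbut-2-enyl)phenoxy]-5-methyl-3-oxocyclohex-1-en-1-yl trifluoromethanesulfonate (racemic) | CC1CC(=O)C(Oc2ccc(CC=C(C)C)c(OCOC)c2)=C(OS(=O)(=O)C(F)(F)F)C1
F6 | step 10 | 3-(hydroxymethyl)-2-[3-(methoxymethoxy)-4-(3-methylbut-2-enyl)phenoxy]-5-methylcyclohex-2-en-1-one (racemic) | OCC1=C(Oc2ccc(CC=C(C)C)c(OCOC)c2)C(=O)CC(C)C1
F7 | step 16 | 2-acetoxy-6-[2-acetoxy-6-(acetoxymethyl)-4-methylphenoxy]-3-(3-methylbut-2-enyl)benzoic acid | CC(=O)OCc1cc(C)cc(OC(C)=O)c1Oc1ccc(CC=C(C)C)c(OC(C)=O)c1C(=O)O
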